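Ring B is hexasubstituted, and its adjacent carbons C1 (CO2Me) and C2 (CH3), with the C6 methoxy group beside C1, are made together: a C1–C2 aryne, polarised by that C6–OMe, takes methyl at C2 from MeLi and CO2 at the resulting C1 anion, forming both C–C bonds in one operation. The aryne precursor is a pentasubstituted fluoroarene (F, OMe, MOM-protected phenol, two methyls) whose only ring hydrogen sits between F and OMe; a temporary silyl group shields that hydrogen while the second methyl is installed. The acid is esterified, unmasked and acylated with a benzyl-protected ring A acid chloride built from 2,5-dimethylresorcinol, then debenzylated.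

Key step: step 6

Remark: ring B is numbered C1 (CO2Me), C2 (CH3), C3 (CH3), C4 (O-acyl), C5 (CH3), C6 (OMe); because the C–H between F and OMe becomes the most acidic ring position once the first methyl is in place, it is masked as a Me3Si group during the second methylation.

Step 1
Reactants: 1 3-fluoro-5-methoxyphenol
Product: 2 1-fluoro-3-methoxy-5-(methoxymethoxy)benzene
Conditions: MOMCl, K2CO3, acetone, 0 °C to rt
Reagents that add atoms: chloromethyl methyl ether, COCCl
Why: Williamson O-alkylation of the phenoxide with the reactive α-chloro ether should give the methoxymethyl ether, which keeps the two ring B oxygens distinct and later directs lithiation.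

Step 2
Reactants: 2 1-fluoro-3-methoxy-5-(methoxymethoxy)benzene
Product: 4 1-fluoro-5-methoxy-3-(methoxymethoxy)-2-methylbenzene, via aryllithium 3 (not isolated)
Conditions: n-BuLi, THF, −78 °C; MeI, −78 °C to rt
Reagents that add atoms: iodomethane, CI
Why: Directed ortho-metalation: of the three ring hydrogens the one between F and OMOM is favoured both by the inductive effect of fluorine and by chelation of lithium by the acetal, the 2-fluoroaryllithium 3 keeps its fluoride at −78 °C, and MeI alkylates it at that temperature.

Step 3
Reactants: 4 1-fluoro-5-methoxy-3-(methoxymethoxy)-2-methylbenzene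
Product: 6 [2-fluoro-6-methoxy-4-(methoxymethoxy)-3-methylphenyl]trimethylsilane, via aryllithium 5 (not isolated)
Conditions: LiN(iPr)2, Me3SiCl (present from the start), THF, −78 °C
Reagents that add atoms: chlorotrimethylsilane, C[Si](C)(C)Cl
Why: Deprotonation by the lithium amide is governed by acidity and should remove only the hydrogen flanked by F and OMe (the hydrogen between OMOM and OMe is not acidic enough for an amide base), and silylation of 5 as it forms masks exactly the position that must stay unsubstituted for the aryne step (ortho-lithiation with in situ silyl trapping, used as a blocking tactic).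

Step 4
Reactants: 6 [2-fluoro-6-methoxy-4-(methoxymethoxy)-3-methylphenyl]trimethylsilane
Product: 8 [2-fluoro-6-methoxy-4-(methoxymethoxy)-3,5-dimethylphenyl]trimethylsilane, via aryllithium 7 (not isolated)
Conditions: n-BuLi, TMEDA, THF, 0 °C; MeI, 0 °C to rt
Reagents that add atoms: iodomethane, CI
Why: Directed ortho-metalation at the only remaining ring hydrogen, which lies between OMOM and OMe, followed by methylation can give only the required dimethyl pattern, and since no lithium sits next to fluorine no aryne can form at 0 °C.

Step 5
Reactants: 8 [2-fluoro-6-methoxy-4-(methoxymethoxy)-3,5-dimethylphenyl]trimethylsilane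
Product: 9 1-fluoro-5-methoxy-3-(methoxymethoxy)-2,4-dimethylbenzene
Conditions: Bu4NF·3H2O, THF, 50 °C
Reagents that add atoms: none
Why: Fluoride-promoted protodesilylation should cleave the aryl–Si bond because the aryl carbanion leaving silicon is stabilised by the ortho F and OMe groups, while the MOM ether, the methyl ether and the C–F bond are inert to fluoride.

Step 6
Reactants: 9 1-fluoro-5-methoxy-3-(methoxymethoxy)-2,4-dimethylbenzene
Product: 13 2-methoxy-4-(methoxymethoxy)-3,5,6-trimethylbenzoic acid, via 2-fluoroaryllithium 10 (not isolated), via aryne 11 (not isolated), via 2-methylaryllithium 12 (not isolated)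
Conditions: s-BuLi (1.0 equiv), THF, −78 °C; MeLi (4 equiv), −78 to 0 °C; CO2, −78 °C to rt; cold 1 M HCl
Reagents that add atoms: methyllithium, [Li]C; carbon dioxide, O=C=O
Why: s-BuLi removes the single ring hydrogen at C1, acidified by the flanking F and OMe, to give 10, which is stable at −78 °C and on warming loses LiF to the C1–C2 aryne 11; MeLi, already present in excess, adds across the strained triple bond (carbolithiation) to give 12, which CO2 converts into the carboxylate. The closest known reaction type is aryne generation from 3-fluoroanisoles with alkyllithiums followed by regioselective carbolithiation and carboxylation, the established route to 6-alkyl-2-methoxybenzoic acids. No ring is closed and no stereocentre is formed. The step needs one selectivity, the direction of addition: the C6 methoxy group, through its inductive effect on the distorted aryne and through chelation of lithium, places the negative charge at the adjacent C1 and so sends methyl to the distal C2, and a methyl nucleophile is small enough to enter beside the C3 methyl. Using exactly one equivalent of s-BuLi and having MeLi in excess before the mixture is warmed should keep s-butyl addition and self-addition of the hindered aryllithium 10 to the aryne in check. The product is an acid and should be separable from neutral by-products by base extraction.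

Step 7
Reactants: 13 2-methoxy-4-(methoxymethoxy)-3,5,6-trimethylbenzoic acid
Product: 14 methyl 2-methoxy-4-(methoxymethoxy)-3,5,6-trimethylbenzoate
Conditions: MeI, K2CO3, DMF, rt
Reagents that add atoms: iodomethane, CI
Why: O-alkylation of the carboxylate by MeI (SN2 at the methyl group) is indifferent to the two ortho substituents that would block Fischer esterification, and the MOM ether is stable to base.

Step 8
Reactants: 14 methyl 2-methoxy-4-(methoxymethoxy)-3,5,6-trimethylbenzoate
Product: 15 methyl 4-hydroxy-2-methoxy-3,5,6-trimethylbenzoate
Conditions: HCl (cat.), MeOH, 50 °C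
Reagents that add atoms: none
Why: Acid-catalysed acetal cleavage (MOM removal by transacetalisation to methanol) should free the C4 phenol, while the di-ortho-substituted methyl ester and the aryl methyl ether are inert under these conditions.

Step 9
Reactants: 16 2,5-dimethylresorcinol
Product: 17 4,6-dibromo-2,5-dimethylbenzene-1,3-diol
Conditions: NBS (2 equiv), MeCN, 0 °C
Reagents that add atoms: N-bromosuccinimide, O=C1CCC(=O)N1Br
Why: Electrophilic aromatic bromination: the two free ring positions are equivalent and each is ortho to one hydroxyl and para to the other, so two equivalents of NBS should give the symmetrical dibromide.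

Step 10
Reactants: 17 4,6-dibromo-2,5-dimethylbenzene-1,3-diol
Product: 18 1,5-dibromo-2,4-bis(benzyloxy)-3,6-dimethylbenzene
Conditions: BnBr, K2CO3, DMF, 60 °C
Reagents that add atoms: benzyl bromide, BrCc1ccccc1
Why: Williamson etherification of both phenols; benzyl ethers are chosen because they survive BuLi at −78 °C and acyl chloride formation (a MOM ether ortho to an acyl chloride would cyclise) and can be removed at the end without acid or base.

Step 11
Reactants: 18 1,5-dibromo-2,4-bis(benzyloxy)-3,6-dimethylbenzene
Product: 20 2,4-bis(benzyloxy)-5-bromo-3,6-dimethylbenzoic acid, via aryllithium 19 (not isolated)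
Conditions: n-BuLi (1.0 equiv), THF, −78 °C; CO2, −78 °C to rt; 1 M HCl
Reagents that add atoms: carbon dioxide, O=C=O
Why: Bromine–lithium exchange is fast at −78 °C and should stop at the monolithio stage because one equivalent of n-BuLi is used and the first aryllithium deactivates the second bromide; the two bromides are equivalent, so carboxylation gives a single acid.

Step 12
Reactants: 20 2,4-bis(benzyloxy)-5-bromo-3,6-dimethylbenzoic acid
Product: 22 2,4-bis(benzyloxy)-5-formyl-3,6-dimethylbenzoic acid, via dilithio species 21 (not isolated)
Conditions: n-BuLi (2.2 equiv), THF, −78 °C; DMF, −78 to 0 °C; 1 M HCl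
Reagents that add atoms: N,N-dimethylformamide, CN(C)C=O
Why: The first equivalent of n-BuLi forms the hindered lithium carboxylate, which resists addition at −78 °C, the second effects bromine–lithium exchange, and formylation of the aryllithium with DMF (Bouveault aldehyde synthesis) should give the aldehyde on acidic hydrolysis of the hemiaminal.

Step 13
Reactants: 22 2,4-bis(benzyloxy)-5-formyl-3,6-dimethylbenzoic acid; 15 methyl 4-hydroxy-2-methoxy-3,5,6-trimethylbenzoate
Product: 25 3-methoxy-4-(methoxycarbonyl)-2,5,6-trimethylphenyl 2,4-bis(benzyloxy)-5-formyl-3,6-dimethylbenzoate, via acid chloride 23 (not isolated), via sodium phenoxide 24 (not isolated)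
Conditions: 22, (COCl)2, DMF (cat.), CH2Cl2, 0 °C to rt, then evaporation; 15, NaH, THF, 0 °C, then 23 in THF, rt to 50 °C
Reagents that add atoms: none
Why: Oxalyl chloride with catalytic DMF (Vilsmeier-type activation) should convert the acid into acyl chloride 23 without harming the benzyl ethers or the non-enolisable aldehyde, and O-acylation of the preformed sodium phenoxide 24, a small and strongly nucleophilic anion suited to two di-ortho-substituted partners, should give the depside ester.

Step 14
Reactants: 25 3-methoxy-4-(methoxycarbonyl)-2,5,6-trimethylphenyl 2,4-bis(benzyloxy)-5-formyl-3,6-dimethylbenzoate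
Product: 26 methyl 4-[(5-formyl-2,4-dihydroxy-3,6-dimethylbenzoyl)oxy]-2-methoxy-3,5,6-trimethylbenzoate
Conditions: H2 (1 atm), 10% Pd/C, EtOAc, rt
Reagents that add atoms: none
Why: Catalytic hydrogenolysis of the two aryl benzyl ethers should be much faster than reduction of the doubly ortho-substituted aryl aldehyde, and the aryl ester, methyl ester and methyl ether are inert, so the reaction is stopped as soon as 25 is consumed.

Compound list
1 | 3-fluoro-5-methoxyphenol | COc1cc(O)cc(F)c1 | starting material
2 | 1-fluoro-3-methoxy-5-(methoxymethoxy)benzene | COCOc1cc(F)cc(OC)c1 | intermediate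
3 | [2-fluoro-4-methoxy-6-(methoxymethoxy)phenyl]lithium (not isolated) | [Li]c1c(F)cc(OC)cc1OCOC | intermediate
4 | 1-fluoro-5-methoxy-3-(methoxymethoxy)-2-methylbenzene | Cc1c(F)cc(OC)cc1OCOC | intermediate
5 | [2-fluoro-6-methoxy-4-(methoxymethoxy)-3-methylphenyl]lithium (not isolated) | [Li]c1c(F)c(C)c(OCOC)cc1OC | intermediate
6 | [2-fluoro-6-methoxy-4-(methoxymethoxy)-3-methylphenyl]trimethylsilane | C[Si](C)(C)c1c(F)c(C)c(OCOC)cc1OC | intermediate
7 | [4-fluoro-2-methoxy-6-(methoxymethoxy)-5-methyl-3-(trimethylsilyl)phenyl]lithium (not isolated) | [Li]c1c(OC)c([Si](C)(C)C)c(F)c(C)c1OCOC | intermediate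
8 | [2-fluoro-6-methoxy-4-(methoxymethoxy)-3,5-dimethylphenyl]trimethylsilane | C[Si](C)(C)c1c(F)c(C)c(OCOC)c(C)c1OC | intermediate
9 | 1-fluoro-5-methoxy-3-(methoxymethoxy)-2,4-dimethylbenzene (aryne precursor; the same compound as 1-fluoro-3-methoxy-5-(methoxymethoxy)-4,6-dimethylbenzene) | COc1cc(F)c(C)c(OCOC)c1C | intermediate
10 | [2-fluoro-6-methoxy-4-(methoxymethoxy)-3,5-dimethylphenyl]lithium (not isolated) | [Li]c1c(F)c(C)c(OCOC)c(C)c1OC | intermediate
11 | 3-methoxy-5-(methoxymethoxy)-4,6-dimethylbenzyne (not isolated) | COC1=C(C)C(OCOC)=C(C)C#C1 | intermediate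
12 | [2-methoxy-4-(methoxymethoxy)-3,5,6-trimethylphenyl]lithium (not isolated) | [Li]c1c(C)c(C)c(OCOC)c(C)c1OC | intermediate
13 | 2-methoxy-4-(methoxymethoxy)-3,5,6-trimethylbenzoic acid | OC(=O)c1c(C)c(C)c(OCOC)c(C)c1OC | intermediate
14 | methyl 2-methoxy-4-(methoxymethoxy)-3,5,6-trimethylbenzoate | COC(=O)c1c(C)c(C)c(OCOC)c(C)c1OC | intermediate
15 | methyl 4-hydroxy-2-methoxy-3,5,6-trimethylbenzoate | COC(=O)c1c(C)c(C)c(O)c(C)c1OC | intermediate
16 | 2,5-dimethylresorcinol (2,5-dimethylbenzene-1,3-diol) | Cc1cc(O)c(C)c(O)c1 | starting material
17 | 4,6-dibromo-2,5-dimethylbenzene-1,3-diol | Cc1c(O)c(Br)c(C)c(Br)c1O | intermediate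
18 | 1,5-dibromo-2,4-bis(benzyloxy)-3,6-dimethylbenzene | Cc1c(OCc2ccccc2)c(Br)c(C)c(Br)c1OCc1ccccc1 | intermediate
19 | [2,4-bis(benzyloxy)-5-bromo-3,6-dimethylphenyl]lithium (not isolated) | [Li]c1c(C)c(Br)c(OCc2ccccc2)c(C)c1OCc1ccccc1 | intermediate
20 | 2,4-bis(benzyloxy)-5-bromo-3,6-dimethylbenzoic acid | OC(=O)c1c(C)c(Br)c(OCc2ccccc2)c(C)c1OCc1ccccc1 | intermediate
21 | lithium 2,4-bis(benzyloxy)-5-lithio-3,6-dimethylbenzoate (not isolated) | [Li]OC(=O)c1c(C)c([Li])c(OCc2ccccc2)c(C)c1OCc1ccccc1 | intermediate
22 | 2,4-bis(benzyloxy)-5-formyl-3,6-dimethylbenzoic acid | OC(=O)c1c(C)c(C=O)c(OCc2ccccc2)c(C)c1OCc1ccccc1 | intermediate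
23 | 2,4-bis(benzyloxy)-5-formyl-3,6-dimethylbenzoyl chloride (not isolated) | O=C(Cl)c1c(C)c(C=O)c(OCc2ccccc2)c(C)c1OCc1ccccc1 | intermediate
24 | sodium 3-methoxy-4-(methoxycarbonyl)-2,5,6-trimethylphenolate (not isolated) | [Na+].[O-]c1c(C)c(C)c(C(=O)OC)c(OC)c1C | intermediate
25 | 3-methoxy-4-(methoxycarbonyl)-2,5,6-trimethylphenyl 2,4-bis(benzyloxy)-5-formyl-3,6-dimethylbenzoate | COC(=O)c1c(C)c(C)c(OC(=O)c2c(C)c(C=O)c(OCc3ccccc3)c(C)c2OCc2ccccc2)c(C)c1OC | intermediate
26 | methyl 4-[(5-formyl-2,4-dihydroxy-3,6-dimethylbenzoyl)oxy]-2-methoxy-3,5,6-trimethylbenzoate (CNP0316552.0) | COC(=O)c1c(C)c(C)c(OC(=O)c2c(C)c(C=O)c(O)c(C)c2O)c(C)c1OC | target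

Total step count: 14. Longest linear sequence: 10 steps (steps 1–8, 13 and 14, from 3-fluoro-5-methoxyphenol); the ring A branch (steps 9–12) joins at step 13.

Steps most likely to fail

1. Step 6 (key step). What may go wrong: the aryne may be consumed by addition of still-unreacted 2-fluoroaryllithium, or methyl may add without regiocontrol, so that carboxylation gives mixtures. Fallback without an aryne: setting out from 9, lithiation with s-BuLi at −78 °C as before and carboxylation of 10 at −78 °C, before any LiF is lost, should give 2-fluoro-6-methoxy-4-(methoxymethoxy)-3,5-dimethylbenzoic acid F1. Excess MeLi (THF, −78 °C to rt) should then replace the fluoride ortho to the lithium carboxylate by methyl through carboxylate-assisted nucleophilic aromatic substitution (addition–elimination, a known reaction of ortho-fluorobenzoic acids with organolithium reagents; fluoride leaves in preference to methoxide). The route is rejoined at 13.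

2. Step 13. What may go wrong: acylation may stall because the acyl chloride and the phenoxide each carry two ortho substituents, with loss of the acid chloride to hydrolysis on work-up. Fallback through an acylium-type donor instead of an acyl chloride and a phenoxide: setting out from 22 and 15, (CF3CO)2O in toluene at rt should convert 22 into 2,4-bis(benzyloxy)-5-formyl-3,6-dimethylbenzoic trifluoroacetic anhydride F2. This mixed anhydride ionises readily for an electron-rich 2,6-disubstituted benzoyl group and should acylate the free phenol 15 under acidic conditions, the standard way to hindered depside esters. The route is rejoined at 25.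

3. Step 14. What may go wrong: hydrogenation of the formyl group (to hydroxymethyl or methyl) may compete with cleavage of the benzyl ethers. Fallback by Lewis acid dealkylation instead of reduction: setting out from 25, BCl3 with pentamethylbenzene as benzyl cation scavenger (CH2Cl2, −78 °C) should remove both benzyl groups, each activated by chelation to an ortho carbonyl group. At this temperature the ring B methyl ether and both esters should survive. The route is rejoined at 26, and no new compound is made (F0).

Further compounds
F1 | step 6 | 2-fluoro-6-methoxy-4-(methoxymethoxy)-3,5-dimethylbenzoic acid | OC(=O)c1c(F)c(C)c(OCOC)c(C)c1OC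
F2 | step 13 | 2,4-bis(benzyloxy)-5-formyl-3,6-dimethylbenzoic trifluoroacetic anhydride | O=C(OC(=O)C(F)(F)F)c1c(C)c(C=O)c(OCc2ccccc2)c(C)c1OCc1ccccc1
F0 | step 14 | none | none
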